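**Retrosynthetic overview**
- Rings A and B, all 20 carbons and the C5/C10 ring-fusion stereocentres are taken intact from (−)-sclareol. No ring is formed, so the order of events is C2–O, then ring B oxygenation, then the side chain.
- The C15 alcohol comes from lipase cleavage of a primary allylic acetate, which comes from a [3,3] shift of the C13 tertiary allylic acetate (C15–O bond, E-alkene).
- The trans-diaxial 6β,7α-diacetate comes from α-face hydride reduction of a 7α-acetoxy-8-en-6-one. That ketone comes from the key new C7–O bond: deconjugative α-acetoxylation of a 7-en-6-one, which sets C7 and the Δ8 alkene.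
- The 7-en-6-one comes from allylic oxidation of the Δ7 alkene, made by dehydrating the C8 tertiary alcohol.
- The C2 acetate comes from a biocatalytic 2α C–H hydroxylation of sclareol.

Assumption: the SMILES is read as the normal-series labdane (13E)-2α,6β,7α-triacetoxylabda-8,13-dien-15-ol (2S,5S,6S,7S,10S), and (−)-sclareol counts as a cheap commercial starting material.

**Route**

Step 1
Reactants: 1 (−)-sclareol [(13R)-labd-14-ene-8α,13-diol]
Product: 2 2α-hydroxysclareol [(13R)-labd-14-ene-2α,8α,13-triol]
Conditions: fungal strain (panel hit for 2α-hydroxylation, growing whole cells), glucose–peptone medium, air, 27 °C, 5 d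
Reagents that add atoms: dioxygen O=O
Why: Cytochrome P450 C–H hydroxylation (whole-cell biotransformation) abstracts the exposed equatorial 2α-hydrogen of ring A and rebounds oxygen with retention, setting the 2α C–O stereocentre while the vinyl group and both tertiary alcohols are untouched; ring-A hydroxylation of sclareol by fungal cultures is a known biotransformation.

Step 2
Reactants: 2 2α-hydroxysclareol
Product: 3 (13R)-2α,13-diacetoxylabd-14-en-8α-ol
Conditions: Ac2O, Et3N, DMAP (cat.), CH2Cl2, 23 °C, 24 h
Reagents that add atoms: acetic anhydride CC(=O)OC(C)=O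
Why: DMAP-catalysed acylation esterifies the secondary 2α-OH and the acyclic tertiary allylic 13-OH but not the much more hindered ring tertiary 8α-OH.

Step 3
Reactants: 3 (13R)-2α,13-diacetoxylabd-14-en-8α-ol
Product: 4 (13R)-2α,13-diacetoxylabda-7,14-diene
Conditions: Burgess reagent, PhH, 50 °C
Reagents that add atoms: none
Why: Burgess dehydration (syn-elimination through the sulfamate ester) removes the equatorial 8α-OH together with the cis axial 7α-H, the C9–H being shielded by the side chain and C10, so the Δ7 trisubstituted alkene is expected as the main isomer (the Δ8(17) isomer is removed on AgNO3–silica), and the neutral conditions spare the tertiary allylic acetate.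

Step 4
Reactants: 4 (13R)-2α,13-diacetoxylabda-7,14-diene
Product: 5 (13R)-2α,13-diacetoxylabda-7,14-dien-6-one
Conditions: Rh2(cap)4 (dirhodium tetrakis(caprolactamate), 1 mol %), t-BuOOH, K2CO3, CH2Cl2, 23 °C
Reagents that add atoms: tert-butyl hydroperoxide CC(C)(C)OO
Why: Radical allylic oxidation converts C6, the only allylic ring methylene, into the conjugated ketone; the vinyl group has no allylic hydrogens and the acetates are inert.

Step 5
Reactants: 5 (13R)-2α,13-diacetoxylabda-7,14-dien-6-one
Product: 7 (13R)-2α,7α,13-triacetoxylabda-8,14-dien-6-one, via silyl dienol ether 6 (not isolated)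
Conditions: TMSOTf, Et3N, CH2Cl2, 0 → 23 °C, 12 h (thermodynamic control); evaporate, pentane filtration; then Pb(OAc)4 (tetravalent lead), PhH, 10 °C; aq NaHCO3
Reagents that add atoms: Pb(OAc)4 CC(=O)O[Pb](OC(C)=O)(OC(C)=O)OC(C)=O (acetoxy group at C7); TMSOTf C[Si](C)(C)OS(=O)(=O)C(F)(F)F (silyl group of 6 only)
Why: Proposed new method: deconjugative α-acetoxylation of a linear silyl dienol ether, in which the equilibrated homoannular 6-silyloxy-6,8-diene 6 exchanges silicon for lead at oxygen and the O-bound lead enolate collapses by reductive transfer of an acetate ligand through a five-membered cyclic transition state that can reach only C7 (the vinylogous carbon C9 is fully substituted, out of reach and too hindered for the bulky lead centre), from the α-face because the β-face is screened by the axial C19 and C20 methyl groups, so the C7–O bond, the 7α stereocentre (also the thermodynamically preferred pseudoaxial epimer, avoiding strain with the C17 methyl) and the tetrasubstituted C8=C9 alkene are set together; the closest known reaction type is the Rubottom-type Pb(OAc)4 α-acetoxylation of simple silyl enol ethers and α′-acetoxylation of cross-conjugated 2-silyloxydienes, which has not been shown for a linear 1-silyloxy-1,3-diene with a fully substituted γ-carbon.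

Step 6
Reactants: 7 (13R)-2α,7α,13-triacetoxylabda-8,14-dien-6-one
Product: 8 (13R)-2α,7α,13-triacetoxylabda-8,14-dien-6β-ol
Conditions: NaBH4, CeCl3·7H2O, MeOH–THF, −78 °C
Reagents that add atoms: none
Why: Luche-type 1,2-reduction delivers hydride to C6 from the α-face because the β-face is blocked by the syn-axial C19 and C20 methyl groups, setting the axial 6β alcohol trans-diaxial to the 7α-acetate (so no acyl migration), and at −78 °C the acetates and the enolisable C7 centre survive.

Step 7
Reactants: 8 (13R)-2α,7α,13-triacetoxylabda-8,14-dien-6β-ol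
Product: 9 (13R)-2α,6β,7α,13-tetraacetoxylabda-8,14-diene
Conditions: Ac2O, DMAP, pyridine, 50 °C
Reagents that add atoms: acetic anhydride CC(=O)OC(C)=O
Why: DMAP-catalysed acetylation under forcing conditions esterifies the hindered axial 6β-OH without touching any stereocentre.

Step 8
Reactants: 9 (13R)-2α,6β,7α,13-tetraacetoxylabda-8,14-diene
Product: 10 (13E)-2α,6β,7α,15-tetraacetoxylabda-8,13-diene
Conditions: PdCl2(MeCN)2 (5 mol %, divalent palladium), THF, 23 °C
Reagents that add atoms: none
Why: Cyclisation-induced [3,3] allylic acetate rearrangement moves the acetate from C13 to C15 through a chair-like acetoxonium intermediate with the C12 chain equatorial, forming the C15–O bond and mainly the E trisubstituted alkene (the minor Z isomer is removed by chromatography), while the C7 acetate beside the tetrasubstituted alkene cannot engage the catalyst.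

Step 9
Reactants: 10 (13E)-2α,6β,7α,15-tetraacetoxylabda-8,13-diene
Product: 11 (13E)-2α,6β,7α-triacetoxylabda-8,13-dien-15-ol (CNP0305346.2)
Conditions: Candida antarctica lipase B (immobilised), pH 7 phosphate buffer–acetone, 30 °C
Reagents that add atoms: none
Why: Lipase-catalysed ester hydrolysis is selective for the unhindered primary allylic acetate over the three secondary ring acetates, which sit on a bulky decalin (two of them axial), and so releases the C15 alcohol of the target.

**Compound list**

1 | (−)-sclareol [(13R)-labd-14-ene-8α,13-diol] | C1CC(C)(C)[C@@H]2CC[C@@](C)(O)[C@H](CC[C@@](C)(O)C=C)[C@@]2(C)C1 | starting material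
2 | 2α-hydroxysclareol [(13R)-labd-14-ene-2α,8α,13-triol] | O[C@H]1CC(C)(C)[C@@H]2CC[C@@](C)(O)[C@H](CC[C@@](C)(O)C=C)[C@@]2(C)C1 | intermediate
3 | (13R)-2α,13-diacetoxylabd-14-en-8α-ol | CC(=O)O[C@H]1CC(C)(C)[C@@H]2CC[C@@](C)(O)[C@H](CC[C@@](C)(OC(C)=O)C=C)[C@@]2(C)C1 | intermediate
4 | (13R)-2α,13-diacetoxylabda-7,14-diene | CC(=O)O[C@H]1CC(C)(C)[C@@H]2CC=C(C)[C@H](CC[C@@](C)(OC(C)=O)C=C)[C@@]2(C)C1 | intermediate
5 | (13R)-2α,13-diacetoxylabda-7,14-dien-6-one | CC(=O)O[C@H]1CC(C)(C)[C@@H]2C(=O)C=C(C)[C@H](CC[C@@](C)(OC(C)=O)C=C)[C@@]2(C)C1 | intermediate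
6 | silyl dienol ether [(13R)-2α,13-diacetoxy-6-(trimethylsilyloxy)labda-6,8,14-triene] | CC(=O)O[C@H]1CC(C)(C)[C@@H]2C(O[Si](C)(C)C)=CC(C)=C(CC[C@@](C)(OC(C)=O)C=C)[C@@]2(C)C1 | intermediate
7 | (13R)-2α,7α,13-triacetoxylabda-8,14-dien-6-one | CC(=O)O[C@H]1CC(C)(C)[C@@H]2C(=O)[C@@H](OC(C)=O)C(C)=C(CC[C@@](C)(OC(C)=O)C=C)[C@@]2(C)C1 | intermediate
8 | (13R)-2α,7α,13-triacetoxylabda-8,14-dien-6β-ol | CC(=O)O[C@H]1CC(C)(C)[C@@H]2[C@H](O)[C@@H](OC(C)=O)C(C)=C(CC[C@@](C)(OC(C)=O)C=C)[C@@]2(C)C1 | intermediate
9 | (13R)-2α,6β,7α,13-tetraacetoxylabda-8,14-diene | CC(=O)O[C@H]1CC(C)(C)[C@@H]2[C@H](OC(C)=O)[C@@H](OC(C)=O)C(C)=C(CC[C@@](C)(OC(C)=O)C=C)[C@@]2(C)C1 | intermediate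
10 | (13E)-2α,6β,7α,15-tetraacetoxylabda-8,13-diene | CC(=O)O[C@H]1CC(C)(C)[C@@H]2[C@H](OC(C)=O)[C@@H](OC(C)=O)C(C)=C(CC/C(C)=C/COC(C)=O)[C@@]2(C)C1 | intermediate
11 | (13E)-2α,6β,7α-triacetoxylabda-8,13-dien-15-ol (CNP0305346.2) | CC(=O)O[C@H]1CC(C)(C)[C@@H]2[C@H](OC(C)=O)[C@@H](OC(C)=O)C(C)=C(CC/C(C)=C/CO)[C@@]2(C)C1 | target

**Step count and risks**

Total step count: 9. Longest linear sequence: 9 steps (1 to 11).

The three steps most likely to fail:

Step 1 (site selectivity and yield of the whole-cell hydroxylation; 3β- and 18-hydroxylation compete). The fallback sets out from 1 and masks the only alkene. Pyridinium tribromide in CH2Cl2 at 0 °C adds bromine across the vinyl group to give (13R)-14,15-dibromolabdane-8α,13-diol F1. A chemical C–H hydroxylation with retention, Mn(OTf)2(PDP) (divalent manganese, enantiomer as required for the 2α alcohol), H2O2 and AcOH in hexafluoroisopropanol, then oxidises the most exposed methylene that is remote from the deactivating oxygen and bromine substituents, giving (13R)-14,15-dibromolabdane-2α,8α,13-triol F2. Zn dust in AcOH–EtOH removes the two bromines, restores the vinyl group and returns to the route at 2.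

Step 3 (regiochemistry of the dehydration; Δ8(17) and Δ8(9) isomers compete). The fallback sets out from 3. SOCl2 and pyridine in CH2Cl2 at −78 °C eliminate the chlorosulfite towards the C17 hydrogens, the only ones anti-periplanar to the equatorial leaving group, and give the exocyclic alkene (13R)-2α,13-diacetoxylabda-8(17),14-diene F3. Catalytic SeO2 with t-BuOOH hydroxylates its allylic ring position to give (13R)-2α,13-diacetoxylabda-8(17),14-dien-7α-ol F4. A reductive allylic transposition (2-nitrobenzenesulfonylhydrazide, PPh3, DEAD, THF, −30 → 23 °C) replaces the hydroxyl by a diazene that loses N2, delivering hydrogen to C17 and moving the alkene to C7=C8 regiospecifically. This returns to the route at 4.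

Step 5 (the proposed new acetoxylation; possible failures are the exocyclic dienol ether isomer, attack at C9 instead of C7, or the 7β epimer). The fallback uses known chemistry, sets out from 5 through the same silyl dienol ether 6, and accepts oxygenation at the vinylogous carbon. Dimethyldioxirane in acetone at −40 °C (vinylogous Rubottom oxidation) followed by a mild acid work-up gives (13R)-2α,13-diacetoxy-9α-hydroxylabda-7,14-dien-6-one F5. NaBH4 with CeCl3·7H2O at −78 °C reduces the ketone from the α-face to (13R)-2α,13-diacetoxylabda-7,14-diene-6β,9α-diol F6. Ph3SiOReO3 (heptavalent rhenium, 2 mol %) in Et2O at 0 °C transposes the tertiary allylic 9α-hydroxyl suprafacially to C7 and gives the more substituted alkene, (13R)-2α,13-diacetoxylabda-8,14-diene-6β,7α-diol F7. Ac2O, DMAP and pyridine at 50 °C acetylate both hydroxyls, returning to the route at 9. The sequence reaches the same compound whether oxygen first enters at C7 or C9, but it still depends on dienol ether 6 forming as the endocyclic isomer.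

Further compounds
F1 | step 1 | (13R)-14,15-dibromolabdane-8α,13-diol (C14 epimers) | C1CC(C)(C)[C@@H]2CC[C@@](C)(O)[C@H](CC[C@@](C)(O)C(Br)CBr)[C@@]2(C)C1
F2 | step 1 | (13R)-14,15-dibromolabdane-2α,8α,13-triol (C14 epimers) | O[C@H]1CC(C)(C)[C@@H]2CC[C@@](C)(O)[C@H](CC[C@@](C)(O)C(Br)CBr)[C@@]2(C)C1
F3 | step 3 | (13R)-2α,13-diacetoxylabda-8(17),14-diene | CC(=O)O[C@H]1CC(C)(C)[C@@H]2CCC(=C)[C@H](CC[C@@](C)(OC(C)=O)C=C)[C@@]2(C)C1
F4 | step 3 | (13R)-2α,13-diacetoxylabda-8(17),14-dien-7α-ol | CC(=O)O[C@H]1CC(C)(C)[C@@H]2C[C@@H](O)C(=C)[C@H](CC[C@@](C)(OC(C)=O)C=C)[C@@]2(C)C1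
F5 | step 5 | (13R)-2α,13-diacetoxy-9α-hydroxylabda-7,14-dien-6-one | CC(=O)O[C@H]1CC(C)(C)[C@@H]2C(=O)C=C(C)[C@](O)(CC[C@@](C)(OC(C)=O)C=C)[C@@]2(C)C1
F6 | step 5 | (13R)-2α,13-diacetoxylabda-7,14-diene-6β,9α-diol | CC(=O)O[C@H]1CC(C)(C)[C@@H]2[C@H](O)C=C(C)[C@](O)(CC[C@@](C)(OC(C)=O)C=C)[C@@]2(C)C1
F7 | step 5 | (13R)-2α,13-diacetoxylabda-8,14-diene-6β,7α-diol | CC(=O)O[C@H]1CC(C)(C)[C@@H]2[C@H](O)[C@@H](O)C(C)=C(CC[C@@](C)(OC(C)=O)C=C)[C@@]2(C)C1
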